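The route rests on cutting ring A (C1–C5, C10) across C3–C4 and C5–C10. This traces the cis methyl pair on tertiary C4 and quaternary C5, together with the C2 oxygen, back to (E)-tiglic aldehyde and a 1-amino-3-silyloxybutadiene. One catalytic enantioselective Diels–Alder reaction forms both bonds, ring A and both stereocentres, and acid then unveils the C1=C10 enone on which ring B (C5–C10) is built. The precursors are the commercial enal and the diene made in one step from 4-(dimethylamino)but-3-en-2-one. The remaining stereocentres are relayed from C5: trans fusion by dissolving-metal reduction, then bulky-hydride reduction, enolate hydroxylation, directed epoxidation and trans-diaxial epoxide opening.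

Key step: step 2

Remarks on the chemistry (one line each):
- Numbering: all intermediates carry the eremophilane numbers of the target (ring A = C1–C5, C10; ring B = C5–C10; C14 on C5, C15 on C4); β is the face of the C5 methyl.
- Check: enone 6 (R at the quaternary carbon, S at the methine) has the C4/C5 configuration of the target, both methyl groups β and cis.
- Carbon nucleophiles should add to C10 of the C1=C10 enone anti to the C4 and C5 methyl groups, which leads to the cis-fused series. The trans fusion (H-10 anti to C14) is therefore set by hydrogen delivery to a C10-substituted enone (step 6).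
- The isopropenyl group enters after the C9 oxygen, so that C7 never carries its axial substituent next to a carbonyl group.
- In step 2 whichever catalyst enantiomer gives the R quaternary centre of 6 is used.
- Assumption: Grignard reagents 8 and 24 and acid 26 are bought (24 can also be made from 2-bromopropene and Mg).

Step 1
Reactants: 1 (E)-4-(dimethylamino)but-3-en-2-one
Product: 3 (E)-1-(dimethylamino)-3-(tert-butyldimethylsilyloxy)buta-1,3-diene, via sodium dienolate 2 (not isolated)
Conditions: NaN(SiMe3)2, THF, −78 °C; TBSCl, −78 °C → rt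
Reagents that add atoms: tert-butyldimethylsilyl chloride, CC(C)(C)[Si](C)(C)Cl
Why: Kinetic deprotonation of the methyl ketone of the vinylogous amide and O-silylation of the cross-conjugated enolate (enolate O-silylation) is the standard entry to this diene class; no stereocentre is formed and the E enamine geometry is kept.

Step 2
Reactants: 3 (E)-1-(dimethylamino)-3-(tert-butyldimethylsilyloxy)buta-1,3-diene; 4 (E)-2-methylbut-2-enal (tiglic aldehyde)
Product: 6 (1R,6S)-1,6-dimethyl-4-oxocyclohex-2-ene-1-carbaldehyde [(4R,5S)-4-formyl-4,5-dimethylcyclohex-2-enone], via cycloadduct 5 (not isolated)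
Conditions: trans-2,2-dimethyl-α,α,α′,α′-tetra(1-naphthyl)-1,3-dioxolane-4,5-dimethanol (1-naphthyl TADDOL, 20 mol%, one enantiomer, whichever gives 6), toluene, −78 → −40 °C; then aq. HF, MeCN, 0 °C
Reagents that add atoms: none
Why: The electron-rich diene adds in a concerted, asynchronous [4+2] cycloaddition to the aldehyde, which is activated by a single hydrogen bond from one TADDOL hydroxyl; the closest known reaction is the TADDOL-catalysed Diels–Alder reaction of this diene class with α-substituted acroleins. Ring A is closed by intermolecular suprafacial six-membered cycloaddition that forms C3–C4 and C5–C10 in one event. The cis relation of C14 and C15 follows stereospecifically from the E geometry of the dienophile, and the absolute configuration at C4 and C5 from the naphthyl groups of the bound catalyst, which shield one face of the aldehyde. The step needs C3 (the CH2 terminus) to bond to the β carbon, which the push–pull polarisation of the diene secures, and the endo/exo question at C10 is erased when HF removes Me2NH and the silyl group to give the C1=C10 enone.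

Step 3
Reactants: 6 (1R,6S)-1,6-dimethyl-4-oxocyclohex-2-ene-1-carbaldehyde
Product: 7 (4R,5S)-4-ethenyl-4,5-dimethylcyclohex-2-en-1-one
Conditions: Ph3PCH3Br, KN(SiMe3)2, THF, 0 °C; then 6 (1.0 equiv ylide), −78 → 0 °C
Reagents that add atoms: methyltriphenylphosphonium bromide, C[P+](c1ccccc1)(c1ccccc1)c1ccccc1.[Br-]
Why: Wittig methylenation is much faster at the aldehyde than at the conjugated ketone, so one equivalent of ylide at low temperature should turn C6 into the vinyl carbon without touching the enone; no stereocentre is formed.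

Step 4
Reactants: 7 (4R,5S)-4-ethenyl-4,5-dimethylcyclohex-2-en-1-one; 8 but-3-enylmagnesium bromide
Product: 10 (4R,5S)-3-(but-3-enyl)-4-ethenyl-4,5-dimethylcyclohex-2-en-1-one, via trimethylsilyl enol ether 9 (not isolated)
Conditions: CuBr·SMe2 (10 mol%), Me3SiCl, THF, −78 °C; crude 9: Pd(OAc)2 (1 equiv), MeCN, rt
Reagents that add atoms: none
Why: Copper-catalysed conjugate addition of the Grignard reagent, accelerated and trapped by Me3SiCl, attaches C9 to C10 and gives the C1=C2 silyl enol ether regiospecifically, and Saegusa–Ito oxidation (β-hydride loss from C10, the only position available) restores the C1=C10 enone, so the transient C10 centre is erased on purpose.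

Step 5
Reactants: 10 (4R,5S)-3-(but-3-enyl)-4-ethenyl-4,5-dimethylcyclohex-2-en-1-one
Product: 11 (4S,4aS)-4,4a-dimethyl-4,4a,7,8-tetrahydronaphthalen-2(3H)-one (C1=C10 enone, C6=C7 alkene)
Conditions: second-generation Grubbs catalyst RuCl2(=CHPh)(H2IMes)(PCy3) (3 mol%), CH2Cl2, 40 °C
Reagents that add atoms: none
Why: Ring-closing metathesis of the two monosubstituted alkenes closes ring B as a cyclohexene (C6=C7) with loss of ethene, while the electron-poor trisubstituted enone alkene stays inert; no stereocentre is formed.

Step 6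
Reactants: 11 (4S,4aS)-4,4a-dimethyl-4,4a,7,8-tetrahydronaphthalen-2(3H)-one
Product: 13 trans-fused 4β,5β-dimethyl-10αH-11,12,13-trinoreremophil-6-en-2-one, via lithium enolate 12 (not isolated)
Conditions: Li, NH3(l), THF, t-BuOH (1 equiv), −78 °C; then NH4Cl
Reagents that add atoms: none
Why: In this dissolving-metal (Birch-type) enone reduction the β-carbanion at C10 is protonated axially, in the chair-like arrangement that keeps overlap with the enolate, which puts H-10 anti to the C5 methyl and should give the trans-fused decalone, while the isolated C6=C7 alkene survives.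

Step 7
Reactants: 13 trans-fused 4β,5β-dimethyl-10αH-11,12,13-trinoreremophil-6-en-2-one
Product: 14 4β,5β-dimethyl-10αH-11,12,13-trinoreremophil-6-en-2α-ol
Conditions: LiBH(s-Bu)3, THF, −78 °C; then NaOH, H2O2
Reagents that add atoms: none
Why: The bulky hydride attacks the C2 ketone along the equatorial path, avoiding the axial hydrogens at C4 and C10, and should give the axial 2α-alcohol, as in trans-fused 2-decalones and 3-oxo-5α-steroids (substrate-controlled ketone reduction).

Step 8
Reactants: 14 4β,5β-dimethyl-10αH-11,12,13-trinoreremophil-6-en-2α-ol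
Product: 15 2α-(tert-butyldimethylsilyloxy)-10αH-11,12,13-trinoreremophil-6-ene
Conditions: TBSCl, imidazole, DMF, 40 °C
Reagents that add atoms: tert-butyldimethylsilyl chloride, CC(C)(C)[Si](C)(C)Cl
Why: Standard silylation of a secondary alcohol masks the C2 hydroxyl against the oxidations and the strong base that follow; no stereocentre is touched.

Step 9
Reactants: 15 2α-(tert-butyldimethylsilyloxy)-10αH-11,12,13-trinoreremophil-6-ene
Product: 16 2α-(tert-butyldimethylsilyloxy)-10αH-11,12,13-trinoreremophil-6-en-8-one
Conditions: Rh2(cap)4 (dirhodium tetracaprolactamate, 1 mol%), t-BuOOH, K2CO3 (cat.), CH2Cl2, rt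
Reagents that add atoms: tert-butyl hydroperoxide, CC(C)(C)OO
Why: In this rhodium-catalysed allylic oxidation the only allylic C–H bonds are at C8 because C5 is quaternary, and the peroxy radical should couple at the unhindered C8 end of the allyl radical, so the mixed peroxide collapses to the C6=C7–C8=O enone; no stereocentre is formed.

Step 10
Reactants: 16 2α-(tert-butyldimethylsilyloxy)-10αH-11,12,13-trinoreremophil-6-en-8-one
Product: 18 2α-(tert-butyldimethylsilyloxy)-9α-hydroxy-10αH-11,12,13-trinoreremophil-6-en-8-one, via potassium dienolate 17 (not isolated)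
Conditions: KN(SiMe3)2, THF, −78 °C; 2-(phenylsulfonyl)-3-phenyloxaziridine; AcOH
Reagents that add atoms: 2-(phenylsulfonyl)-3-phenyloxaziridine, O=S(=O)(c1ccccc1)N1OC1c1ccccc1
Why: The enone can be deprotonated only at C9 (C7 is vinylic, C5 is quaternary), and the cross-conjugated dienolate should be hydroxylated by the N-sulfonyloxaziridine (enolate hydroxylation) from the α face, anti to the C5 methyl that is 1,3-syn to C9, giving the equatorial 9α-alcohol, which is also the more stable epimer of this enolisable centre.

Step 11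
Reactants: 18 2α-(tert-butyldimethylsilyloxy)-9α-hydroxy-10αH-11,12,13-trinoreremophil-6-en-8-one
Product: 19 the C8 4-methylbenzenesulfonylhydrazone of 18
Conditions: TsNHNH2, EtOH, AcOH (cat.), 50 °C
Reagents that add atoms: 4-methylbenzenesulfonohydrazide, Cc1ccc(cc1)S(=O)(=O)NN
Why: Condensation of the ketone with the sulfonyl hydrazide (hydrazone formation) prepares the reductive alkene transposition, and C9 already holds its preferred equatorial configuration, so the weak acid should not change it.

Step 12
Reactants: 19 the C8 4-methylbenzenesulfonylhydrazone of 18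
Product: 22 2α-(tert-butyldimethylsilyloxy)-10αH-11,12,13-trinoreremophil-7-en-9α-ol, via N-boryl tosylhydrazide 20 (not isolated), via allyl diazene 21 (not isolated)
Conditions: catecholborane (excess), CHCl3, 0 °C; NaOAc·3H2O, 60 °C
Reagents that add atoms: none
Why: In this reduction of an α,β-unsaturated tosylhydrazone with alkene transposition, hydride adds to C8, acetate expels sulfinate and the allyl diazene loses N2 by a retro-ene hydrogen shift to C6, which moves the alkene regiospecifically to C7=C8 and leaves the 9α-hydroxyl allylic; C6 becomes CH2, so no new stereocentre results.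

Step 13
Reactants: 22 2α-(tert-butyldimethylsilyloxy)-10αH-11,12,13-trinoreremophil-7-en-9α-ol
Product: 23 2α-(tert-butyldimethylsilyloxy)-7α,8α-epoxy-10αH-11,12,13-trinoreremophilan-9α-ol
Conditions: mCPBA, NaHCO3, CH2Cl2, 0 °C
Reagents that add atoms: 3-chloroperoxybenzoic acid, OOC(=O)c1cccc(Cl)c1
Why: Hydroxyl-directed peracid epoxidation delivers oxygen to the face of the allylic 9α-hydroxyl, and the axial C5 methyl blocks the β face at C7, so both effects should give the 7α,8α-epoxide.

Step 14
Reactants: 23 2α-(tert-butyldimethylsilyloxy)-7α,8α-epoxy-10αH-11,12,13-trinoreremophilan-9α-ol; 24 isopropenylmagnesium bromide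
Product: 25 2α-(tert-butyldimethylsilyloxy)-7αH,10αH-eremophil-11-ene-8α,9α-diol (7β-isopropenyl)
Conditions: CuI (20 mol%), THF, −30 → 0 °C; aq. NH4Cl
Reagents that add atoms: none
Why: Copper-catalysed Grignard opening of the epoxide follows the Fürst–Plattner rule on the rigid trans-decalin: anti attack that leads directly to a chair is possible only at C7 from the β face, so inversion at C7 should give the trans-diaxial 7β-isopropenyl/8α-hydroxyl pair, as in the C2 opening of 2α,3α-epoxy-5α-steroids, and the cis 9α-alkoxide cannot undergo Payne migration.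

Step 15
Reactants: 25 2α-(tert-butyldimethylsilyloxy)-7αH,10αH-eremophil-11-ene-8α,9α-diol; 26 (Z)-3-methylpent-2-enoic acid
Product: 28 2α-(tert-butyldimethylsilyloxy)-8α-hydroxy-7αH,10αH-eremophil-11-en-9α-yl (Z)-3-methylpent-2-enoate, via O-acylisourea 27 (not isolated)
Conditions: DCC, DMAP (10 mol%), CH2Cl2, 0 °C → rt
Reagents that add atoms: none
Why: In this Steglich esterification the equatorial C9 hydroxyl should be acylated in preference to the axial C8 hydroxyl, which is flanked by the branched C7, and carbodiimide activation without amine base and with little DMAP avoids ketene formation, so the Z geometry of the acid is kept.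

Step 16
Reactants: 28 2α-(tert-butyldimethylsilyloxy)-8α-hydroxy-7αH,10αH-eremophil-11-en-9α-yl (Z)-3-methylpent-2-enoate
Product: 29 2α,8α-dihydroxy-7αH,10αH-eremophil-11-en-9α-yl (Z)-3-methylpent-2-enoate (target)
Conditions: HF·pyridine, THF, 0 °C → rt
Reagents that add atoms: none
Why: Buffered fluoride cleavage of the silyl ether (desilylation) is compatible with the enoate, the isopropenyl group and the cis hydroxy ester, and basic fluoride sources that could start acyl migration are avoided.

Compound list
1 | (E)-4-(dimethylamino)but-3-en-2-one | CC(=O)/C=C/N(C)C | starting material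
2 | sodium (E)-4-(dimethylamino)buta-1,3-dien-2-olate | [Na+].[O-]C(=C)/C=C/N(C)C | intermediate (not isolated)
3 | (E)-1-(dimethylamino)-3-(tert-butyldimethylsilyloxy)buta-1,3-diene | C=C(O[Si](C)(C)C(C)(C)C)/C=C/N(C)C | intermediate
4 | (E)-2-methylbut-2-enal (tiglic aldehyde) | C/C=C(\C)C=O | starting material
5 | (1R,2S,6S)-4-(tert-butyldimethylsilyloxy)-2-(dimethylamino)-1,6-dimethylcyclohex-3-ene-1-carbaldehyde (endo adduct, NMe2 cis to CHO) | O=C[C@]1(C)[C@@H](C)CC(O[Si](C)(C)C(C)(C)C)=C[C@@H]1N(C)C | intermediate (not isolated)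
6 | (1R,6S)-1,6-dimethyl-4-oxocyclohex-2-ene-1-carbaldehyde [(4R,5S)-4-formyl-4,5-dimethylcyclohex-2-enone, ring A] | O=C[C@]1(C)[C@@H](C)CC(=O)C=C1 | intermediate
7 | (4R,5S)-4-ethenyl-4,5-dimethylcyclohex-2-en-1-one | C=C[C@]1(C)[C@@H](C)CC(=O)C=C1 | intermediate
8 | but-3-enylmagnesium bromide | C=CCC[Mg]Br | starting material
9 | 3-(but-3-enyl)-4-ethenyl-4,5-dimethyl-1-(trimethylsilyloxy)cyclohexene, side chain on C10 anti to the methyl groups (expected epimer) | C=C[C@]1(C)[C@@H](C)CC(O[Si](C)(C)C)=C[C@@H]1CCC=C | intermediate (not isolated)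
10 | (4R,5S)-3-(but-3-enyl)-4-ethenyl-4,5-dimethylcyclohex-2-en-1-one | C=C[C@]1(C)[C@@H](C)CC(=O)C=C1CCC=C | intermediate
11 | (4S,4aS)-4,4a-dimethyl-4,4a,7,8-tetrahydronaphthalen-2(3H)-one | C1=C[C@]2(C)[C@@H](C)CC(=O)C=C2CC1 | intermediate
12 | lithium enolate (C1=C2–OLi) of 13 | C1=C[C@]2(C)[C@@H](C)CC([O-])=C[C@H]2CC1.[Li+] | intermediate (not isolated)
13 | trans-fused 4β,5β-dimethyl-10αH-11,12,13-trinoreremophil-6-en-2-one | C1=C[C@]2(C)[C@@H](C)CC(=O)C[C@H]2CC1 | intermediate
14 | 4β,5β-dimethyl-10αH-11,12,13-trinoreremophil-6-en-2α-ol | C1=C[C@]2(C)[C@@H](C)C[C@H](O)C[C@H]2CC1 | intermediate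
15 | 2α-(tert-butyldimethylsilyloxy)-10αH-11,12,13-trinoreremophil-6-ene | C1=C[C@]2(C)[C@@H](C)C[C@H](O[Si](C)(C)C(C)(C)C)C[C@H]2CC1 | intermediate
16 | 2α-(tert-butyldimethylsilyloxy)-10αH-11,12,13-trinoreremophil-6-en-8-one | O=C1C=C[C@]2(C)[C@@H](C)C[C@H](O[Si](C)(C)C(C)(C)C)C[C@H]2C1 | intermediate
17 | potassium 6,8-dien-8-olate of 16 | [K+].[O-]C=1C=C[C@]2(C)[C@@H](C)C[C@H](O[Si](C)(C)C(C)(C)C)C[C@H]2C=1 | intermediate (not isolated)
18 | 2α-(tert-butyldimethylsilyloxy)-9α-hydroxy-10αH-11,12,13-trinoreremophil-6-en-8-one | O=C1C=C[C@]2(C)[C@@H](C)C[C@H](O[Si](C)(C)C(C)(C)C)C[C@H]2[C@@H]1O | intermediate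
19 | C8 4-methylbenzenesulfonylhydrazone of 18 (C=N geometry not defined) | Cc1ccc(cc1)S(=O)(=O)NN=C1C=C[C@]2(C)[C@@H](C)C[C@H](O[Si](C)(C)C(C)(C)C)C[C@H]2[C@@H]1O | intermediate
20 | N-(1,3,2-benzodioxaborol-2-yl) tosylhydrazide at C8, C9 hydroxyl O-borylated (C8 configuration not defined, lost in the next event) | Cc1ccc(cc1)S(=O)(=O)NN(B3Oc4ccccc4O3)C5C=C[C@]6(C)[C@@H](C)C[C@H](O[Si](C)(C)C(C)(C)C)C[C@H]6[C@@H]5OB7Oc8ccccc8O7 | intermediate (not isolated)
21 | 8-diazenyl-2α-(tert-butyldimethylsilyloxy)-10αH-11,12,13-trinoreremophil-6-en-9α-ol (C8 configuration not defined) | N=NC1C=C[C@]2(C)[C@@H](C)C[C@H](O[Si](C)(C)C(C)(C)C)C[C@H]2[C@@H]1O | intermediate (not isolated)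
22 | 2α-(tert-butyldimethylsilyloxy)-10αH-11,12,13-trinoreremophil-7-en-9α-ol | C1=CC[C@]2(C)[C@@H](C)C[C@H](O[Si](C)(C)C(C)(C)C)C[C@H]2[C@@H]1O | intermediate
23 | 2α-(tert-butyldimethylsilyloxy)-7α,8α-epoxy-10αH-11,12,13-trinoreremophilan-9α-ol | O1[C@@H]2C[C@]3(C)[C@@H](C)C[C@H](O[Si](C)(C)C(C)(C)C)C[C@H]3[C@H](O)[C@H]12 | intermediate
24 | isopropenylmagnesium bromide | C=C(C)[Mg]Br | starting material
25 | 2α-(tert-butyldimethylsilyloxy)-7αH,10αH-eremophil-11-ene-8α,9α-diol | C=C(C)[C@H]1C[C@]2(C)[C@@H](C)C[C@H](O[Si](C)(C)C(C)(C)C)C[C@H]2[C@H](O)[C@@H]1O | intermediate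
26 | (Z)-3-methylpent-2-enoic acid | OC(=O)/C=C(/C)CC | starting material
27 | N,N′-dicyclohexyl-O-[(Z)-3-methylpent-2-enoyl]isourea | C1CCCCC1N=C(NC1CCCCC1)OC(=O)/C=C(/C)CC | intermediate (not isolated)
28 | 2α-(tert-butyldimethylsilyloxy)-8α-hydroxy-7αH,10αH-eremophil-11-en-9α-yl (Z)-3-methylpent-2-enoate | C=C(C)[C@H]1C[C@]2(C)[C@@H](C)C[C@H](O[Si](C)(C)C(C)(C)C)C[C@H]2[C@H](OC(=O)/C=C(/C)CC)[C@@H]1O | intermediate
29 | 2α,8α-dihydroxy-7αH,10αH-eremophil-11-en-9α-yl (Z)-3-methylpent-2-enoate | C=C(C)[C@H]1C[C@]2(C)[C@@H](C)C[C@H](O)C[C@H]2[C@H](OC(=O)/C=C(/C)CC)[C@@H]1O | target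

Total step count: 16. Longest linear sequence: 16 steps (fully linear from 1; compounds 4, 8, 24 and 26 enter as bought).

Steps most likely to fail

1. Step 2. The trisubstituted enal may add too slowly at the temperature at which the hydrogen-bonded pathway dominates, so that the uncatalysed background reaction erodes facial selectivity or conversion stalls. The fallback replaces catalyst control by auxiliary control and sets out from 4. 4-Methoxybut-3-en-2-one is condensed with (2S,5S)-2,5-diphenylpyrrolidine (MeOH, rt) to give (E)-4-[(2S,5S)-2,5-diphenylpyrrolidin-1-yl]but-3-en-2-one F1. Treatment with KN(SiMe3)2 and TBSCl (THF, −78 °C) should convert it into the twofold-symmetric 1-(2,5-diphenylpyrrolidin-1-yl)-3-(tert-butyldimethylsilyloxy)buta-1,3-diene F2. F2 and 4 should combine without catalyst (toluene, 0 °C → rt), the phenyl groups shielding one face of the diene, to give the cycloadduct F3. Aqueous HF in MeCN should then release the recoverable amine and return the route to 6. The (2S,5S) antipode is assumed to lead to 6; otherwise the (2R,5R) amine is used.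

2. Step 14. The branched alkenyl group must arrive axially at C7 past the syn-axial C5 methyl; if this is slow, halide opening of the epoxide by the magnesium salt or Lewis-acid rearrangement of the epoxide can take over. The fallback uses a slim sp nucleophile and builds the isopropenyl group afterwards; it sets out from 23. Et2AlC≡CSiMe3 (toluene, 0 °C → rt) should open the epoxide at C7 in the same trans-diaxial sense to give 2α-(tert-butyldimethylsilyloxy)-7β-(trimethylsilylethynyl)-10αH-11,12,13-trinoreremophilane-8α,9α-diol F4. K2CO3 in MeOH should remove the alkynyl silyl group to give the 7β-ethynyl diol F5. Zirconium-catalysed carboalumination (AlMe3, Cp2ZrCl2 cat., CH2Cl2) places methyl on the internal alkyne carbon, and protonolysis of the vinylalane with water should give the isopropenyl group, returning the route to 25.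

3. Step 9. The allyl radical can be captured at its other end (C6) and the enone can be oxidised further, which would cost regioselectivity and mass balance. The fallback separates oxygen delivery from oxidation and sets out from 15. SeO2 (cat.) with t-BuOOH (CH2Cl2, rt) acts by an ene reaction and a [2,3] shift that can deliver oxygen only to C8, the sole allylic CH2, and should give 2α-(tert-butyldimethylsilyloxy)-10αH-11,12,13-trinoreremophil-6-en-8-ol F6 as a mixture of C8 epimers. Dess–Martin periodinane (CH2Cl2, rt) should oxidise it, returning the route to 16.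

Further compounds
F1 | step 2 | (E)-4-[(2S,5S)-2,5-diphenylpyrrolidin-1-yl]but-3-en-2-one | CC(=O)/C=C/N1[C@H](c2ccccc2)CC[C@H]1c3ccccc3
F2 | step 2 | (E)-1-[(2S,5S)-2,5-diphenylpyrrolidin-1-yl]-3-(tert-butyldimethylsilyloxy)buta-1,3-diene | C=C(O[Si](C)(C)C(C)(C)C)/C=C/N1[C@H](c2ccccc2)CC[C@H]1c3ccccc3
F3 | step 2 | 4-(tert-butyldimethylsilyloxy)-2-[(2S,5S)-2,5-diphenylpyrrolidin-1-yl]-1,6-dimethylcyclohex-3-ene-1-carbaldehyde (ring configuration as in 5) | O=C[C@]1(C)[C@@H](C)CC(O[Si](C)(C)C(C)(C)C)=C[C@@H]1N3[C@H](c2ccccc2)CC[C@H]3c4ccccc4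
F4 | step 14 | 2α-(tert-butyldimethylsilyloxy)-7β-(trimethylsilylethynyl)-10αH-11,12,13-trinoreremophilane-8α,9α-diol | C[Si](C)(C)C#C[C@H]1C[C@]2(C)[C@@H](C)C[C@H](O[Si](C)(C)C(C)(C)C)C[C@H]2[C@H](O)[C@@H]1O
F5 | step 14 | 2α-(tert-butyldimethylsilyloxy)-7β-ethynyl-10αH-11,12,13-trinoreremophilane-8α,9α-diol | C#C[C@H]1C[C@]2(C)[C@@H](C)C[C@H](O[Si](C)(C)C(C)(C)C)C[C@H]2[C@H](O)[C@@H]1O
F6 | step 9 | 2α-(tert-butyldimethylsilyloxy)-10αH-11,12,13-trinoreremophil-6-en-8-ol (C8 epimers) | OC1C=C[C@]2(C)[C@@H](C)C[C@H](O[Si](C)(C)C(C)(C)C)C[C@H]2C1
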